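The oxolane ring (numbering: O1, C2 aryl, C3 hydroxymethyl, C4 benzyl, C5) is dissected into a formaldehyde unit (O1–C5) and a C2–C3–C4 1,3-zwitterion. C2 is the benzylic carbon whose trimethoxyphenyl group stabilises positive charge; C4 is a malonate carbon. The zwitterion is stored as an enantioenriched donor–acceptor cyclopropane. A Lewis-acid (3+2) annulation with formaldehyde forges C4–C5 and O1–C2 in one operation, with inversion at C2. The geminal diester at C4 is then used twice: one ester is tied to the C3 arm as a cis-fused lactone, fixing the C3/C4 cis relationship, and the other is excised. The lactone carbonyl carbon finally becomes the benzylic CH2 by hydrazone–boronic acid reductive coupling.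

Key step: step 2

Assumption: the (R)-configured diarylprolinol silyl ether is taken to deliver the (2S,3R)-cyclopropane 3; if the sense of induction were opposite, the (S)-catalyst would be used instead.
Assumption: compounds 1, 2, 4 (as paraformaldehyde) and 11 are purchased.

Step 1
Reactants: 1 (E)-3-(3,4,5-trimethoxyphenyl)prop-2-enal; 2 dimethyl 2-bromomalonate
Product: 3 dimethyl (2S,3R)-2-formyl-3-(3,4,5-trimethoxyphenyl)cyclopropane-1,1-dicarboxylate (formyl trans to aryl)
Conditions: (R)-α,α-diphenylprolinol trimethylsilyl ether (10 mol%), 2,6-lutidine (1.1 equiv), CH2Cl2, 0 → 23 °C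
Reagents that add atoms: none
Why: Organocatalytic Michael-initiated ring closure: the iminium ion of 1 exposes one face of C-β to the bromomalonate anion (catalyst control sets the aryl-bearing carbon), and the enamine so formed displaces bromide in a 3-exo-tet closure that places the formyl group trans to the aryl group.

Step 2
Reactants: 3 dimethyl (2S,3R)-2-formyl-3-(3,4,5-trimethoxyphenyl)cyclopropane-1,1-dicarboxylate; 4 formaldehyde (charged as paraformaldehyde)
Product: 5 dimethyl (4R,5S)-4-formyl-5-(3,4,5-trimethoxyphenyl)oxolane-3,3-dicarboxylate (formyl cis to aryl)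
Conditions: Sn(OTf)2 (10 mol%), (CH2O)n (5 equiv), ClCH2CH2Cl, 23 → 45 °C
Reagents that add atoms: none
Why: Sn(OTf)2 chelates the geminal diester and polarises the C(aryl)–C(malonate) bond of 3; the carbonyl oxygen of formaldehyde opens this bond by backside attack at the benzylic carbon (O1–C2), and the resulting O-alkyl oxocarbenium–malonate zwitterion collapses by aldol-type C4–C5 bond formation. The closest known reaction type is the Lewis-acid-catalysed (3+2) annulation of 2-arylcyclopropane-1,1-diesters with aldehydes. The oxolane ring closes in a 5-(enolexo)-endo-trig mode, the malonate carbon adding to the oxocarbenium carbon that already lies in the forming ring, which is feasible because the acceptor is a cation. C2 is the only stereocentre made: it is set by stereospecific inversion of the benzylic cyclopropane carbon, while C3 is carried through unchanged (cis to the aryl group at this stage) and C4 and C5 are not yet stereogenic. The step needs cleavage of the C2–C4 bond and not of the formyl-activated C2–C3 bond, which bidentate binding of the Lewis acid to the malonate and the better malonate leaving group should secure; it also needs formaldehyde to outcompete the substrate's own aldehyde, which the excess of the small aldehyde and the hindered, electron-poor formyl group should secure. An SN2-like and not an SN1 opening is favoured by the only moderately donating trimethoxyphenyl group and the low temperature.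

Step 3
Reactants: 5 dimethyl (4R,5S)-4-formyl-5-(3,4,5-trimethoxyphenyl)oxolane-3,3-dicarboxylate
Product: 8 methyl (1R,5R,6S)-2-oxo-6-(3,4,5-trimethoxyphenyl)-3,7-dioxabicyclo[3.3.0]octane-1-carboxylate, via trans-formyl diester 6 (not isolated), via hydroxymethyl diester 7 (not isolated)
Conditions: DBU (0.2 equiv), CH2Cl2, 23 °C; then MeOH, NaBH4 (1 equiv), 0 °C; then TsOH·H2O (0.3 equiv), 23 °C
Reagents that add atoms: none
Why: Base-mediated epimerisation of the aldehyde α-carbon (thermodynamic control: the formyl group moves trans to the C2 aryl group, the flanking C4 diester being symmetric, while C2 is untouched), chemoselective NaBH4 reduction of the aldehyde and intramolecular transesterification, in which the new alcohol can reach only the ester on its own face, so that the two esters are told apart and the C3/C4 cis ring fusion is fixed.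

Step 4
Reactants: 8 methyl (1R,5R,6S)-2-oxo-6-(3,4,5-trimethoxyphenyl)-3,7-dioxabicyclo[3.3.0]octane-1-carboxylate
Product: 9 (1R,5R,6S)-6-(3,4,5-trimethoxyphenyl)-3,7-dioxabicyclo[3.3.0]octan-2-one
Conditions: LiCl (3 equiv), H2O (2 equiv), DMSO, 150 °C
Reagents that add atoms: none
Why: Krapcho dealkoxycarbonylation: chloride demethylates the ester, CO2 is lost from the lactone-stabilised carboxylate and the lactone enolate is protonated to the only accessible cis-fused bicycle, which sets C4 with its carbonyl carbon cis to the C3 CH2O arm.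

Step 5
Reactants: 9 (1R,5R,6S)-6-(3,4,5-trimethoxyphenyl)-3,7-dioxabicyclo[3.3.0]octan-2-one
Product: 10 (1R,5R,6S)-6-(3,4,5-trimethoxyphenyl)-3,7-dioxabicyclo[3.3.0]octan-2-ol (lactol, both anomers)
Conditions: iBu2AlH (1.1 equiv), CH2Cl2, −78 °C; aq. KNaC4H4O6 (potassium sodium tartrate) work-up
Reagents that add atoms: none
Why: Partial reduction of a γ-lactone to the lactol with iBu2AlH, whose tetrahedral aluminium alkoxide does not collapse at −78 °C; no stereocentre of the oxolane is touched.

Step 6
Reactants: 10 (1R,5R,6S)-6-(3,4,5-trimethoxyphenyl)-3,7-dioxabicyclo[3.3.0]octan-2-ol; 11 (3,4,5-trimethoxyphenyl)boronic acid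
Product: 13 [(2S,3R,4R)-2-(3,4,5-trimethoxyphenyl)-4-[(3,4,5-trimethoxyphenyl)methyl]oxolan-3-yl]methanol, via tosylhydrazone 12 (not isolated)
Conditions: TsNHNH2 (1.1 equiv), 1,4-dioxane, 80 °C; then 11 (1.5 equiv), K2CO3 (2 equiv), 110 °C
Reagents that add atoms: 4-methylbenzenesulfonohydrazide, Cc1ccc(cc1)S(=O)(=O)NN (its atoms are kept only in intermediate 12 and are lost again before 13)
Why: Reductive coupling of an N-tosylhydrazone with an arylboronic acid: the lactol condenses through its hydroxy-aldehyde form to 12, base releases the diazoalkane (Bamford–Stevens type), the aryl group migrates from boron to carbon with loss of N2 and the benzylic boronic acid is protodeboronated to the CH2Ar group; C4 carries no bond change and should keep its configuration.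

Compound list
1 | (E)-3-(3,4,5-trimethoxyphenyl)prop-2-enal | COc1cc(/C=C/C=O)cc(OC)c1OC | starting material
2 | dimethyl 2-bromomalonate | COC(=O)C(Br)C(=O)OC | starting material
3 | dimethyl (2S,3R)-2-formyl-3-(3,4,5-trimethoxyphenyl)cyclopropane-1,1-dicarboxylate | COC(=O)C1(C(=O)OC)[C@@H](C=O)[C@@H]1c2cc(OC)c(OC)c(OC)c2 | intermediate
4 | formaldehyde (used as paraformaldehyde) | C=O | starting material
5 | dimethyl (4R,5S)-4-formyl-5-(3,4,5-trimethoxyphenyl)oxolane-3,3-dicarboxylate (formyl cis to aryl) | COC(=O)C1(C(=O)OC)CO[C@H](c2cc(OC)c(OC)c(OC)c2)[C@@H]1C=O | intermediate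
6 | dimethyl (4S,5S)-4-formyl-5-(3,4,5-trimethoxyphenyl)oxolane-3,3-dicarboxylate (formyl trans to aryl) | COC(=O)C1(C(=O)OC)CO[C@H](c2cc(OC)c(OC)c(OC)c2)[C@H]1C=O | intermediate
7 | dimethyl (4R,5S)-4-(hydroxymethyl)-5-(3,4,5-trimethoxyphenyl)oxolane-3,3-dicarboxylate | COC(=O)C1(C(=O)OC)CO[C@H](c2cc(OC)c(OC)c(OC)c2)[C@H]1CO | intermediate
8 | methyl (1R,5R,6S)-2-oxo-6-(3,4,5-trimethoxyphenyl)-3,7-dioxabicyclo[3.3.0]octane-1-carboxylate | COC(=O)[C@]12CO[C@H](c3cc(OC)c(OC)c(OC)c3)[C@H]1COC2=O | intermediate
9 | (1R,5R,6S)-6-(3,4,5-trimethoxyphenyl)-3,7-dioxabicyclo[3.3.0]octan-2-one | [C@H]12CO[C@H](c3cc(OC)c(OC)c(OC)c3)[C@H]1COC2=O | intermediate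
10 | (1R,5R,6S)-6-(3,4,5-trimethoxyphenyl)-3,7-dioxabicyclo[3.3.0]octan-2-ol (both anomers) | [C@H]12CO[C@H](c3cc(OC)c(OC)c(OC)c3)[C@H]1COC2O | intermediate
11 | (3,4,5-trimethoxyphenyl)boronic acid | COc1cc(B(O)O)cc(OC)c1OC | starting material
12 | N'-[(E)-{(3S,4R,5S)-4-(hydroxymethyl)-5-(3,4,5-trimethoxyphenyl)oxolan-3-yl}methylidene]-4-methylbenzenesulfonohydrazide | Cc1ccc(cc1)S(=O)(=O)N/N=C/[C@H]1CO[C@H](c2cc(OC)c(OC)c(OC)c2)[C@H]1CO | intermediate
13 | [(2S,3R,4R)-2-(3,4,5-trimethoxyphenyl)-4-[(3,4,5-trimethoxyphenyl)methyl]oxolan-3-yl]methanol | COc1cc(C[C@H]2CO[C@H](c3cc(OC)c(OC)c(OC)c3)[C@H]2CO)cc(OC)c1OC | target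

Total step count: 6. Longest linear sequence: 6 steps (1 → 3 → 5 → 8 → 9 → 10 → 13).

Steps most likely to fail

Step 2. Formaldehyde is a weak oxygen nucleophile, so opening of the activated cyclopropane may be slow. It may then be overtaken by attack of the substrate's own formyl oxygen on a second molecule (oligomerisation), by opening of the formyl-activated C2–C3 bond, or by hydroxymethylation of the enolisable product aldehyde. Ionisation of the benzylic carbon before attack would cost stereospecificity and would show after step 3 as loss of enantiomeric purity. Fallback (sets out from 1 and 2, returns at 8): the annulation is run stepwise with iodide as the ring-opening nucleophile and net retention at the benzylic carbon, which requires the mirror-image cyclopropane. Compounds 1 and 2 are combined as in step 1 but with (S)-α,α-diphenylprolinol trimethylsilyl ether to give dimethyl (2R,3S)-2-formyl-3-(3,4,5-trimethoxyphenyl)cyclopropane-1,1-dicarboxylate F1. Reduction with NaBH4 (MeOH, 0 °C) should give dimethyl (2R,3S)-2-(hydroxymethyl)-3-(3,4,5-trimethoxyphenyl)cyclopropane-1,1-dicarboxylate F2. F2 is lactonised without isolation (TsOH, toluene, 60 °C) to methyl (1S,5R,6S)-2-oxo-6-(3,4,5-trimethoxyphenyl)-3-oxabicyclo[3.1.0]hexane-1-carboxylate F3. Treatment of F3 with MgI2 (1 equiv) and paraformaldehyde 4 in THF at 60 °C should open the cyclopropane by iodide attack at the benzylic carbon with inversion. This gives the magnesium enolate of methyl (4R)-4-[(R)-iodo(3,4,5-trimethoxyphenyl)methyl]-2-oxooxolane-3-carboxylate F4. Reversible aldol addition of this enolate to formaldehyde follows; only the aldolate cis to the iodobenzyl arm can close, by displacement of iodide with a second inversion, and this should deliver 8 directly. Formaldehyde acts here only as an electrophile, no free aldehyde is present and the epimerisation of step 3 is not needed.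

Step 6. The non-stabilised diazoalkane may undergo 1,2-hydride shift or intramolecular O–H insertion faster than capture by boron, and hydrazone/ene-hydrazine tautomerism at 110 °C may epimerise C4. Fallback (sets out from 10, returns at 13): tosylhydrazone 12 is isolated and coupled with 5-bromo-1,2,3-trimethoxybenzene F5 (Pd2(dba)3, XPhos, LiOtBu, 1,4-dioxane, 90 °C; palladium carbene formation, aryl migration and β-hydride elimination). This should give [(2S,3R)-2-(3,4,5-trimethoxyphenyl)-4-[(3,4,5-trimethoxyphenyl)methylidene]oxolan-3-yl]methanol F6. Hydrogenation of F6 (H2, 1 atm, Pd/C, EtOAc) from the face opposite the adjacent C3 hydroxymethyl group should set C4 anew with the benzyl group cis to that arm and give 13.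

Step 4. Chloride may attack the lactone CH2 instead of the methyl ester, so that the lactone carboxylate and not the ester is lost as CO2, which would excise the wrong carbon and unlock the cis ring fusion. Fallback (sets out from 8, returns at 9): saponification of 8 (LiOH, THF–H2O, 23 °C) should give (4R,5S)-4-(hydroxymethyl)-5-(3,4,5-trimethoxyphenyl)oxolane-3,3-dicarboxylic acid F7. Acidification and warming with TsOH in toluene should relactonise the carboxyl group cis to the hydroxymethyl arm to (1R,5R,6S)-2-oxo-6-(3,4,5-trimethoxyphenyl)-3,7-dioxabicyclo[3.3.0]octane-1-carboxylic acid F8. F8 should lose CO2 at 110 °C to give 9.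

Further compounds
F1 | step 2 | dimethyl (2R,3S)-2-formyl-3-(3,4,5-trimethoxyphenyl)cyclopropane-1,1-dicarboxylate | COC(=O)C1(C(=O)OC)[C@H](C=O)[C@H]1c2cc(OC)c(OC)c(OC)c2
F2 | step 2 | dimethyl (2R,3S)-2-(hydroxymethyl)-3-(3,4,5-trimethoxyphenyl)cyclopropane-1,1-dicarboxylate | COC(=O)C1(C(=O)OC)[C@H](CO)[C@H]1c2cc(OC)c(OC)c(OC)c2
F3 | step 2 | methyl (1S,5R,6S)-2-oxo-6-(3,4,5-trimethoxyphenyl)-3-oxabicyclo[3.1.0]hexane-1-carboxylate | COC(=O)[C@@]12C(=O)OC[C@@H]1[C@H]2c3cc(OC)c(OC)c(OC)c3
F4 | step 2 | methyl (4R)-4-[(R)-iodo(3,4,5-trimethoxyphenyl)methyl]-2-oxooxolane-3-carboxylate (formed as its magnesium enolate) | COC(=O)C1C(=O)OC[C@@H]1[C@@H](I)c2cc(OC)c(OC)c(OC)c2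
F5 | step 6 | 5-bromo-1,2,3-trimethoxybenzene | COc1cc(Br)cc(OC)c1OC
F6 | step 6 | [(2S,3R)-2-(3,4,5-trimethoxyphenyl)-4-[(3,4,5-trimethoxyphenyl)methylidene]oxolan-3-yl]methanol | COc1cc(C=C2CO[C@H](c3cc(OC)c(OC)c(OC)c3)[C@H]2CO)cc(OC)c1OC
F7 | step 4 | (4R,5S)-4-(hydroxymethyl)-5-(3,4,5-trimethoxyphenyl)oxolane-3,3-dicarboxylic acid | OC(=O)C1(C(O)=O)CO[C@H](c2cc(OC)c(OC)c(OC)c2)[C@H]1CO
F8 | step 4 | (1R,5R,6S)-2-oxo-6-(3,4,5-trimethoxyphenyl)-3,7-dioxabicyclo[3.3.0]octane-1-carboxylic acid | OC(=O)[C@]12CO[C@H](c3cc(OC)c(OC)c(OC)c3)[C@H]1COC2=O
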